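(The runs stem from a simulated flask with made-up constants; noise was put on by code.)

Capture agent over spent carrier charged stands at 6.00 in the flask, so of those two the carrier is the limiting reagent, and its balance is the one to write.

| setting | Saturday's | Thursday's | flask |
|---|---|---|---|
| substrate | 0.21 M | 0.21 M | 0.21 M |
| salt in the second phase | 1 equiv | 4 equiv | 2.00 equiv |
| capture agent | 0.063 M | 0.063 M | 0.0630 M |
| spent carrier | 5 mol% | 5 mol% | 5 mol% |
| remark | run made earlier | run made earlier |  |
| volume of the second phase over the first |  |  | 1.0 |

- Saturday's (time / h: product / %): 1.33: 4.5; 4.00: 8.2; 8.00: 9.6; 10.0: 9.7; 15.0: 9.1
- Thursday's (time / h: product / %): 1.33: 9.5; 4.00: 19.8; 8.00: 25.2; 10.0: 26.9; 15.0: 28.1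

(scatter of a reading: 0.3 percentage points)

* apparent order in spent carrier when 10 % of the substrate are converted (percent change of the rate of making product for one percent more spent carrier charged)
* apparent order in salt in the second phase when 10 % of the substrate are converted (percent change of the rate of making product for one percent more salt in the second phase charged)
* factor on the rate of making product when 10 % of the substrate are converted if spent carrier is charged twice over

- in the second phase: salt in the second phase, spent salt in the second phase; everything else is in the first
- charges count per volume of the first phase; a concentration in a rate is the amount of a species over the volume of its own phase; every rate counts per litre of the first phase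
- the earlier runs were read with a standard deviation of 0.3 percentage points
- reactions considered so far: spent carrier + salt in the second phase <-> fresh carrier + spent salt in the second phase; substrate + fresh carrier -> product + spent carrier; spent carrier + capture agent -> trapped intermediate
- the earlier runs hold the two phases in the same ratio of volumes as the flask asked about
- no earlier run changes the charge of spent carrier; that part of a forecast is a guess

*Why does product stop in the earlier runs?* Saturday's run levels near 9.7 % and Thursday's near 28.1 %, with most of the substrate unused in both. I read that as carrier lost to capture agent.

*What do you take from those two stops?* Divide each by the loading: 1.94 on Saturday, 5.62 on Thursday. The flask's 2.00 equiv lies midway by ratio between their salt charges, so I take the geometric mean, 3.30. Call that the allowance, the product one charged carrier gives before it is trapped.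

*What does it say at the moment asked about?* By my reckoning the flask should stop near 16.5 %, so at 10 % conversion I put the lost share of the carrier at 0.606.

*And the weak spot?* The order in carrier. Suppose the allowance does not move with the charge; then a given amount of product goes with a given amount of carrier lost. Working carrier is then the charge minus product over allowance, and if the rate follows it, my order is one over one minus the lost share, 2.54. No earlier run changes that charge, so this stays a guess.

*What does the forecast say?* It gives 1.9 in carrier (1.5 to 2.4), 1.6 in salt (1.15 to 2.1) and a factor of 2.85 (2.3 to 3.4), holding that “about half the carrier is dead”. My order stands above its range; we part at the lost share, 0.606 against 0.5.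

    spent carrier + salt in the second phase ⇌ fresh carrier + spent salt in the second phase (K = 0.210, k = 8.80 /M/h)
    substrate + fresh carrier → product + spent carrier (k = 13.0 /M/h)
    spent carrier + capture agent → trapped intermediate (k = 13.0 /M/h)

The flask gives 2.1 in carrier, 1.6 in salt and a factor of 3.02, inside the forecast's ranges, and below my 2.54. A run at another carrier charge with a factor outside 2.3 to 3.4 would overturn the forecast. The allowance put the stop near 16.5 %, and product in the flask stands at 17.3 % after 25.0 h. Against my lost share of 0.606, trapped intermediate in the flask stands at 60.3 % of the catalyst charged after 2.50 h.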